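**Plan**
Cuts: first the bond from C4 of unit 2 to the ether oxygen (the oxygen stays on C4 of unit 3), then the C4–C8 bond between units 1 and 2, and in unit 3 the O1–C2 bond of ring C and the C3–C4 bond.
Enabling feature: in ring C of unit 3 the oxygen on C4 and the aryl-bearing C2 are 1,3-related across oxygenated C3. Tying that oxygen to C2 gives an oxetane (O, C2, C3, C4), which is the [2+2] adduct of the ring A aldehyde (C4=O) and the C2=C3 enol ether of the ring B acetaldehyde.
Forward: the photocycloaddition closes the oxetane. DDQ oxidation at C2 releases its strain to a C2 ketone and leaves the former aldehyde oxygen on C4. The freed ring A phenol and the ketone then close ring C by reductive etherification. A benzylated epicatechin dimer carrying a 4β-benzylthio group on unit 2 is joined to the C4–OH of unit 3 last.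
Stereochemistry: units 1 and 2 come from (−)-epicatechin, and both new C4 substituents enter anti to the axial 3-O group (4β). In unit 3 the C3/C4 relation comes from the oxetane closure and C2 from hydride delivery anti to O3 and O4 (all-cis). The absolute configuration comes from separating the two diastereomeric ethers formed with the enantiopure dimer.

Key step: step 10

Assumption: every compound of the unit 3 series from the oxetane to the flavan-4-ol is racemic and is named and drawn as the enantiomer that ends up in the target; the enol ether is used as a Z/E mixture (Z drawn), since the alkene geometry is lost in the key step.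

Step 1
Reactants: 1 (−)-epicatechin
Product: 2 3,5,7,3',4'-penta-O-benzyl-(−)-epicatechin
Conditions: BnBr (6.5 equiv), NaH (6 equiv), DMF, −20 °C to rt
Reagents that add atoms: benzyl bromide, BrCc1ccccc1
Why: Williamson ether synthesis on the four phenols and the 3-OH, run cold so that the phenoxides are alkylated before ring C can open, and C2 and C3 are not touched.

Step 2
Reactants: 2 penta-O-benzylepicatechin
Product: 3 4β-(2-ethoxyethoxy)-3,5,7,3',4'-penta-O-benzylepicatechin (2,3-cis-3,4-trans)
Conditions: DDQ (2 equiv), 2-ethoxyethanol (10 equiv), CH2Cl2, rt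
Reagents that add atoms: 2-ethoxyethanol, CCOCCO
Why: DDQ benzylic C–H oxidation, in which hydride abstraction from C4–H gives the ring A-stabilised C4 cation and the alcohol traps it from the β face, anti to the axial 3-OBn group, so that the new C4 centre is 3,4-trans.

Step 3
Reactants: 3 4β-(2-ethoxyethoxy)-penta-O-benzylepicatechin
Product: 4 4β-benzylthio-3,5,7,3',4'-penta-O-benzylepicatechin (2,3-cis-3,4-trans)
Conditions: BnSH (5 equiv), TMSOTf (0.1 equiv), CH2Cl2, −78 °C
Reagents that add atoms: phenylmethanethiol, SCc1ccccc1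
Why: Lewis acid-catalysed SN1 thiolysis of the 4-alkoxy group, in which the excess thiol outruns any arene nucleophile and again enters anti to the 3-OBn group, so that C4 stays 4β.

Step 4
Reactants: 3 4β-(2-ethoxyethoxy)-penta-O-benzylepicatechin; 4 4β-benzylthio-penta-O-benzylepicatechin
Product: 5 penta-O-benzylepicatechin-(4β→8)-[4β-benzylthio-penta-O-benzylepicatechin]
Conditions: 4 (4 equiv, excess recovered), TMSOTf (0.2 equiv), CH2Cl2, −78 °C
Reagents that add atoms: none
Why: Friedel–Crafts-type flavan C4–C8 condensation, in which the hard Lewis acid ionises only the C4–O bond of 3 and leaves the C4–S bond of 4 intact, the excess of 4 suppresses self-condensation of 3, and C8 of 4 attacks the cation anti to the 3-OBn group to set the 4β interflavan centre.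

Step 5
Reactants: 6 2,4,6-trihydroxybenzaldehyde
Product: 7 2-hydroxy-4,6-bis(pivaloyloxy)benzaldehyde
Conditions: PivCl (2.05 equiv), Et3N (2.2 equiv), THF, 0 °C
Reagents that add atoms: pivaloyl chloride, CC(C)(C)C(=O)Cl
Why: Selective O-acylation, in which the 4-OH and one ortho OH are esterified and the last ortho OH, held in a hydrogen bond to the formyl oxygen, should resist the bulky acid chloride.

Step 6
Reactants: 7 2-hydroxy-4,6-bis(pivaloyloxy)benzaldehyde
Product: 8 2-(tert-butyldimethylsilyloxy)-4,6-bis(pivaloyloxy)benzaldehyde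
Conditions: TBSCl, imidazole, DMF, rt
Reagents that add atoms: tert-butyldimethylsilyl chloride, CC(C)(C)[Si](C)(C)Cl
Why: Silyl ether formation, which gives the oxygen that becomes O1 a group removable without base and removes the acidic OH that would deactivate the excited aldehyde by proton transfer.

Step 7
Reactants: 9 3,4-dihydroxyphenylacetic acid
Product: 10 benzyl [3,4-bis(benzyloxy)phenyl]acetate
Conditions: BnBr (3.3 equiv), K2CO3, DMF, 60 °C
Reagents that add atoms: benzyl bromide, BrCc1ccccc1
Why: Williamson etherification of both phenols together with carboxylate alkylation in one operation.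

Step 8
Reactants: 10 benzyl [3,4-bis(benzyloxy)phenyl]acetate
Product: 11 [3,4-bis(benzyloxy)phenyl]acetaldehyde
Conditions: i-Bu2AlH (1.1 equiv), toluene, −78 °C; aq. potassium sodium tartrate
Reagents that add atoms: none
Why: Partial ester reduction, in which the tetrahedral aluminium hemiacetal survives at −78 °C and releases the aldehyde only on work-up.

Step 9
Reactants: 11 [3,4-bis(benzyloxy)phenyl]acetaldehyde
Product: 12 tert-butyldimethylsilyl enol ether of 11 (Z/E mixture, Z drawn)
Conditions: TBSOTf, Et3N, CH2Cl2, 0 °C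
Reagents that add atoms: tert-butyldimethylsilyl triflate, CC(C)(C)[Si](C)(C)OS(=O)(=O)C(F)(F)F
Why: Soft enolisation and O-silylation (silyl enol ether formation) of an aldehyde that enolises easily because the enol is conjugated with ring B.

Step 10
Reactants: 8 2-(tert-butyldimethylsilyloxy)-4,6-bis(pivaloyloxy)benzaldehyde; 12 silyl enol ether of 11
Product: 13 (±)-r-2-[3,4-bis(benzyloxy)phenyl]-t-3-(tert-butyldimethylsilyloxy)-c-4-[2-(tert-butyldimethylsilyloxy)-4,6-bis(pivaloyloxy)phenyl]oxetane (aryl groups cis to each other, silyloxy trans to both)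
Conditions: hν (366 nm), 12 (3 equiv), benzene (0.05 M in 8), argon, 10 °C
Reagents that add atoms: none
Why: Proposed new method: light of 366 nm, which 12 does not absorb, takes 8 to its n,π* triplet, whose electrophilic oxygen bonds to C2, the nucleophilic β-carbon of the enol ether, and the triplet 2-oxa-1,4-biradical (α-siloxy radical at C3, benzylic radical at C4) forms the C3–C4 bond after intersystem crossing. The closest known reaction type is the Paternò–Büchi reaction of aromatic aldehydes with silyl enol ethers, which gives 3-silyloxyoxetanes with the silyloxy group trans to the aldehyde aryl, but a β-aryl enol ether has not been used in it. The only ring closed is the oxetane, by radical recombination within the 1,4-biradical (O–C2 first, C3–C4 second). C2 is fixed when the first bond forms and does not matter because step 11 erases it, whereas C3 and C4 are fixed in the closure, where free rotation in the biradical should let the bulky OTBS group avoid both the 2,6-disubstituted ring A aryl on C4 and the ring B aryl on C2 whatever the geometry of 12; the product is racemic. The step needs oxygen-to-C2 regioselectivity and must compete with energy and electron transfer to the styrene-like donor: energy transfer only isomerises 12 towards its Z form, in which allylic strain between OTBS and ring B twists the ring out of conjugation, so this form should quench less, gain little benzylic stabilisation on attack at C3 and behave like an ordinary enol ether, while benzene disfavours the radical ion pair that would lead to the 2-siloxy regioisomer. The excess of 12 and chromatographic removal of any acid-labile 2-siloxy acetal isomer and of any isomer with OTBS cis to ring A complete the control.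

Step 11
Reactants: 13 (±)-2,4-cis-diaryl-3-silyloxyoxetane
Product: 14 (±)-anti-1-[3,4-bis(benzyloxy)phenyl]-2-(tert-butyldimethylsilyloxy)-3-hydroxy-3-[2-(tert-butyldimethylsilyloxy)-4,6-bis(pivaloyloxy)phenyl]propan-1-one
Conditions: DDQ (2 equiv), CH2Cl2/pH 7 buffer (18:1), rt to 40 °C
Reagents that add atoms: water, O
Why: DDQ oxidative cleavage of a 3,4-dialkoxybenzyl-type ether, in which hydride leaves C2–H (the only C–H both α to oxygen and benzylic to an electron-rich ring), water adds and the strained 2-hydroxyoxetane collapses to the aryl ketone and the C4–OH, so that C3 and C4 keep their configuration and the geometrically impossible rear-side attack at C2 by a ring A phenoxide, whose tether and leaving group both hang on C4, is avoided.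

Step 12
Reactants: 14 (±)-anti β-hydroxy-α-silyloxy ketone
Product: 15 (±)-anti-1-[3,4-bis(benzyloxy)phenyl]-2-(tert-butyldimethylsilyloxy)-3-hydroxy-3-[2-hydroxy-4,6-bis(pivaloyloxy)phenyl]propan-1-one
Conditions: KHF2 (2 equiv), MeOH, rt
Reagents that add atoms: none
Why: Chemoselective fluoride desilylation, in which bifluoride cleaves the aryl silyl ether (phenoxide leaving group) but not the secondary alkyl TBS ether or the pivalates, and the nearly neutral medium avoids retro-aldol cleavage and epimerisation at C3.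

Step 13
Reactants: 15 (±)-anti keto phenol
Product: 17 (±)-(2S*,3S*,4S*)-2-[3,4-bis(benzyloxy)phenyl]-3-(tert-butyldimethylsilyloxy)-4-hydroxychroman-5,7-diyl dipivalate (all-cis), via cyclic hemiketal 16 (not isolated)
Conditions: Et3SiH (5 equiv), TMSOTf (0.3 equiv), CH2Cl2, −78 to −40 °C
Reagents that add atoms: none
Why: Reductive etherification, in which acid ionises 16 to a flattened 2-aryl oxocarbenium ion and Et3SiH delivers hydride to C2 from the face opposite the cis C3–OTBS and C4–OH groups, which sets the 2,3-cis relation as in known routes to epi-series flavan-3-ols, while the two pivalates keep ring A too electron-poor for ionisation at C4.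

Step 14
Reactants: 5 dimer 4β-benzyl thioether; 17 (±)-all-cis flavan-4-ol
Product: 18 penta-O-benzylepicatechin-(4β→8)-penta-O-benzylepicatechin-(4β→O→4)-[(2S,3S,4S)-3',4'-di-O-benzyl-3-O-TBS-5,7-di-O-pivaloyl-2,3-cis-3,4-cis-flavan-3,4-diol]
Conditions: 17 (3 equiv, excess recovered), AgBF4 (2.5 equiv), 2,6-di-tert-butyl-4-methylpyridine (3 equiv), 4 Å molecular sieves, CH2Cl2, −40 to 0 °C, dark; preparative HPLC
Reagents that add atoms: none
Why: Thiophile-promoted SN1 etherification, in which AgBF4 removes the benzylthio group, the C4 cation of unit 2 is captured by the only free hydroxyl present from the β face anti to the 3-OBn group (3,4-trans), the hindered pyridine takes up HBF4 so the ether is not re-ionised, the pivalates stop C6 and C8 of 17 from competing as carbon nucleophiles, and the two enantiomers of 17 give two diastereomeric ethers whose separation fixes the absolute configuration of unit 3.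

Step 15
Reactants: 18 fully protected trimer
Product: 19 trimer with free 3-OH in unit 3 (pivalates and twelve benzyl ethers retained)
Conditions: TBAF/AcOH (1:1, 5 equiv), THF, rt to 40 °C
Reagents that add atoms: none
Why: Buffered fluoride desilylation, which removes the hindered secondary TBS ether while the pivalates still deactivate ring A of unit 3, so that the labile C4–O–C4 ether meets neither strong acid nor a conjugated phenoxide.

Step 16
Reactants: 19 desilylated trimer
Product: 20 trimer with free 3-, 5- and 7-OH in unit 3 (twelve benzyl ethers retained)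
Conditions: K2CO3 (0.5 equiv), MeOH/THF, 0 °C to rt
Reagents that add atoms: none
Why: Base-catalysed transesterification (Zemplén-type methanolysis) of the two aryl pivalates, mild enough that the secondary alkoxide on C4 is not expelled from the transient phenoxide.

Step 17
Reactants: 20 dodeca-O-benzyl trimer
Product: 21 CNP0310719.1, epicatechin-(4β→8)-epicatechin-(4β→O→4)-[(2S)-2,3-cis-3,4-cis-flavan-3,3',4,4',5,7-hexol]
Conditions: H2 (1 atm), Pd(OH)2/C, THF/MeOH/H2O, rt, stopped at the calculated uptake
Reagents that add atoms: none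
Why: Catalytic hydrogenolysis under neutral conditions, in which the ten aryl benzyl and two primary-benzyl alkyl ethers should be cleaved much faster than the hindered secondary C4–O–C4 ether and no stereocentre is touched.

**Compound list**
1 | (−)-epicatechin | Oc1cc(O)c2c(c1)O[C@H](c1ccc(O)c(O)c1)[C@H](O)C2 | starting material
2 | 3,5,7,3',4'-penta-O-benzyl-(−)-epicatechin | C(c1ccccc1)Oc1cc(OCc2ccccc2)c2c(c1)O[C@H](c1ccc(OCc3ccccc3)c(OCc3ccccc3)c1)[C@H](OCc1ccccc1)C2 | intermediate
3 | 4β-(2-ethoxyethoxy)-penta-O-benzylepicatechin | C(c1ccccc1)Oc1cc(OCc2ccccc2)c2c(c1)O[C@H](c1ccc(OCc3ccccc3)c(OCc3ccccc3)c1)[C@H](OCc1ccccc1)[C@H]2OCCOCC | intermediate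
4 | 4β-benzylthio-penta-O-benzylepicatechin | C(c1ccccc1)Oc1cc(OCc2ccccc2)c2c(c1)O[C@H](c1ccc(OCc3ccccc3)c(OCc3ccccc3)c1)[C@H](OCc1ccccc1)[C@H]2SCc1ccccc1 | intermediate
5 | penta-O-benzylepicatechin-(4β→8)-[4β-benzylthio-penta-O-benzylepicatechin] | C(c1ccccc1)Oc1cc(OCc2ccccc2)c2c(c1)O[C@H](c1ccc(OCc3ccccc3)c(OCc3ccccc3)c1)[C@H](OCc1ccccc1)[C@H]2c1c(OCc2ccccc2)cc(OCc2ccccc2)c2c1O[C@H](c1ccc(OCc3ccccc3)c(OCc3ccccc3)c1)[C@H](OCc1ccccc1)[C@H]2SCc1ccccc1 | intermediate
6 | 2,4,6-trihydroxybenzaldehyde | O=Cc1c(O)cc(O)cc1O | starting material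
7 | 2-hydroxy-4,6-bis(pivaloyloxy)benzaldehyde | O=Cc1c(O)cc(OC(=O)C(C)(C)C)cc1OC(=O)C(C)(C)C | intermediate
8 | 2-(tert-butyldimethylsilyloxy)-4,6-bis(pivaloyloxy)benzaldehyde | O=Cc1c(O[Si](C)(C)C(C)(C)C)cc(OC(=O)C(C)(C)C)cc1OC(=O)C(C)(C)C | intermediate
9 | 3,4-dihydroxyphenylacetic acid | OC(=O)Cc1ccc(O)c(O)c1 | starting material
10 | benzyl [3,4-bis(benzyloxy)phenyl]acetate | O=C(OCc1ccccc1)Cc1ccc(OCc2ccccc2)c(OCc2ccccc2)c1 | intermediate
11 | [3,4-bis(benzyloxy)phenyl]acetaldehyde | O=CCc1ccc(OCc2ccccc2)c(OCc2ccccc2)c1 | intermediate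
12 | TBS enol ether of 11 (Z drawn) | CC(C)(C)[Si](C)(C)O/C=C\c1ccc(OCc2ccccc2)c(OCc2ccccc2)c1 | intermediate
13 | (±)-2,4-cis-diaryl-3-silyloxyoxetane, silyloxy trans to both aryl groups | O1[C@H](c2ccc(OCc3ccccc3)c(OCc3ccccc3)c2)[C@@H](O[Si](C)(C)C(C)(C)C)[C@@H]1c1c(O[Si](C)(C)C(C)(C)C)cc(OC(=O)C(C)(C)C)cc1OC(=O)C(C)(C)C | intermediate
14 | (±)-anti β-hydroxy-α-silyloxy aryl ketone | O=C(c1ccc(OCc2ccccc2)c(OCc2ccccc2)c1)[C@@H](O[Si](C)(C)C(C)(C)C)[C@@H](O)c1c(O[Si](C)(C)C(C)(C)C)cc(OC(=O)C(C)(C)C)cc1OC(=O)C(C)(C)C | intermediate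
15 | (±)-anti keto phenol | O=C(c1ccc(OCc2ccccc2)c(OCc2ccccc2)c1)[C@@H](O[Si](C)(C)C(C)(C)C)[C@@H](O)c1c(O)cc(OC(=O)C(C)(C)C)cc1OC(=O)C(C)(C)C | intermediate
16 | (±)-cyclic hemiketal (2-hydroxyflavan, C2 undefined) | O[C@H]1c2c(OC(=O)C(C)(C)C)cc(OC(=O)C(C)(C)C)cc2OC(O)(c2ccc(OCc3ccccc3)c(OCc3ccccc3)c2)[C@H]1O[Si](C)(C)C(C)(C)C | intermediate
17 | (±)-all-cis 3-O-TBS-5,7-di-O-pivaloyl-3',4'-di-O-benzylflavan-3,4-diol, (2S,3S,4S) drawn | O[C@H]1c2c(OC(=O)C(C)(C)C)cc(OC(=O)C(C)(C)C)cc2O[C@@H](c2ccc(OCc3ccccc3)c(OCc3ccccc3)c2)[C@H]1O[Si](C)(C)C(C)(C)C | intermediate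
18 | fully protected trimer | C(c1ccccc1)Oc1cc(OCc2ccccc2)c2c(c1)O[C@H](c1ccc(OCc3ccccc3)c(OCc3ccccc3)c1)[C@H](OCc1ccccc1)[C@H]2c1c(OCc2ccccc2)cc(OCc2ccccc2)c2c1O[C@H](c1ccc(OCc3ccccc3)c(OCc3ccccc3)c1)[C@H](OCc1ccccc1)[C@H]2O[C@H]1c2c(OC(=O)C(C)(C)C)cc(OC(=O)C(C)(C)C)cc2O[C@@H](c2ccc(OCc3ccccc3)c(OCc3ccccc3)c2)[C@H]1O[Si](C)(C)C(C)(C)C | intermediate
19 | desilylated trimer | C(c1ccccc1)Oc1cc(OCc2ccccc2)c2c(c1)O[C@H](c1ccc(OCc3ccccc3)c(OCc3ccccc3)c1)[C@H](OCc1ccccc1)[C@H]2c1c(OCc2ccccc2)cc(OCc2ccccc2)c2c1O[C@H](c1ccc(OCc3ccccc3)c(OCc3ccccc3)c1)[C@H](OCc1ccccc1)[C@H]2O[C@H]1c2c(OC(=O)C(C)(C)C)cc(OC(=O)C(C)(C)C)cc2O[C@@H](c2ccc(OCc3ccccc3)c(OCc3ccccc3)c2)[C@H]1O | intermediate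
20 | dodeca-O-benzyl trimer | C(c1ccccc1)Oc1cc(OCc2ccccc2)c2c(c1)O[C@H](c1ccc(OCc3ccccc3)c(OCc3ccccc3)c1)[C@H](OCc1ccccc1)[C@H]2c1c(OCc2ccccc2)cc(OCc2ccccc2)c2c1O[C@H](c1ccc(OCc3ccccc3)c(OCc3ccccc3)c1)[C@H](OCc1ccccc1)[C@H]2O[C@H]1c2c(O)cc(O)cc2O[C@@H](c2ccc(OCc3ccccc3)c(OCc3ccccc3)c2)[C@H]1O | intermediate
21 | CNP0310719.1 | Oc1cc(O)c2c(c1)O[C@H](c1ccc(O)c(O)c1)[C@H](O)[C@H]2c1c(O)cc(O)c2c1O[C@H](c1ccc(O)c(O)c1)[C@H](O)[C@H]2O[C@H]1c2c(O)cc(O)cc2O[C@@H](c2ccc(O)c(O)c2)[C@H]1O | target

**Step count:** 17 steps in total. The longest linear sequence is 11 steps (9 → 10 → 11 → 12 → 13 → 14 → 15 → 17 → 18 → 19 → 20 → 21).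

**Steps most likely to fail**

Step 10. The aldehyde triplet may be drained by energy or electron transfer to the electron-rich styrene-type enol ether. The carbonyl oxygen may bond to the siloxy-bearing carbon instead of C2. The biradical may also close with OTBS cis to the ring A aryl. The fallback sets out from 8 and returns at 14, leaving out 13. Commercial 1-[3,4-bis(benzyloxy)phenyl]ethanone is treated with TBSOTf/Et3N to give its silyl enol ether F1. Rubottom oxidation (mCPBA, NaHCO3, CH2Cl2) with silyl migration gives the α-silyloxy ketone F2. Enolisation with (c-C6H11)2BCl/Et3N in Et2O gives the E enol borinate F3, and its aldol addition to 8 through a closed chair transition state should give the anti aldol, which is 14.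

Step 14. Capture of a hindered cation by a hindered alcohol may be so slow that proton loss from C3 or hydrolysis takes over, and the two diastereomeric ethers may separate poorly. The fallback sets out from 2 and 3 and returns at 18. TMSOTf-catalysed condensation of 3 with an excess of 2 gives the deca-O-benzyl 4β→8 dimer F4. DDQ in CH2Cl2 in the presence of 17 then abstracts hydride from C4–H of the lower unit, by far the most hydridic C–H present. The alcohol traps the cation under non-acidic conditions, so C–H oxidation replaces leaving-group activation.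

Step 11. Hydride abstraction from the stronger C–H bond of the strained ring may be sluggish, which would let unselective oxidation or desilylation compete. The fallback sets out from 13 and returns at 14. Sc(OTf)3-catalysed hydrolysis in wet MeCN opens the oxetane heterolytically at the p-alkoxybenzylic C2–O bond to give the 1,3-diol F5 (either configuration at the new carbinol centre serves). MnO2 in CH2Cl2 then oxidises only the electron-rich benzylic alcohol.

**Further compounds**
F1 | step 10 | 1-[3,4-bis(benzyloxy)phenyl]-1-(tert-butyldimethylsilyloxy)ethene | C=C(O[Si](C)(C)C(C)(C)C)c1ccc(OCc2ccccc2)c(OCc2ccccc2)c1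
F2 | step 10 | 1-[3,4-bis(benzyloxy)phenyl]-2-(tert-butyldimethylsilyloxy)ethanone | O=C(CO[Si](C)(C)C(C)(C)C)c1ccc(OCc2ccccc2)c(OCc2ccccc2)c1
F3 | step 10 | (E)-enol dicyclohexylborinate of F2 | C1CCCCC1B(C1CCCCC1)O/C(c1ccc(OCc2ccccc2)c(OCc2ccccc2)c1)=C/O[Si](C)(C)C(C)(C)C
F4 | step 14 | penta-O-benzylepicatechin-(4β→8)-penta-O-benzylepicatechin | C(c1ccccc1)Oc1cc(OCc2ccccc2)c2c(c1)O[C@H](c1ccc(OCc3ccccc3)c(OCc3ccccc3)c1)[C@H](OCc1ccccc1)[C@H]2c1c(OCc2ccccc2)cc(OCc2ccccc2)c2c1O[C@H](c1ccc(OCc3ccccc3)c(OCc3ccccc3)c1)[C@H](OCc1ccccc1)C2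
F5 | step 11 | (±)-1-[3,4-bis(benzyloxy)phenyl]-2-(tert-butyldimethylsilyloxy)-3-[2-(tert-butyldimethylsilyloxy)-4,6-bis(pivaloyloxy)phenyl]propane-1,3-diol (2,3-anti, C1 undefined) | OC(c1ccc(OCc2ccccc2)c(OCc2ccccc2)c1)[C@@H](O[Si](C)(C)C(C)(C)C)[C@@H](O)c1c(O[Si](C)(C)C(C)(C)C)cc(OC(=O)C(C)(C)C)cc1OC(=O)C(C)(C)C
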